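## Structural features

The target joins three units: a trans-fused 2,2-dimethyloxepane/cyclohexane bicycle (oxepane and ring A), a chain of four methylene groups, and a bicyclo[2.2.2]octan-1-ol that carries a 2-hydroxy-5-sulfooxybenzyl group. In benzoxepine numbering, ring A holds four contiguous stereocentres: the methyl-bearing C7, the tertiary carbinol C6, the angular quaternary C5a and the ring-fusion carbon C9a bonded to the ether oxygen. The bicyclooctane holds four more: the bridgehead carbinol, the bridgehead CH, the arylmethyl-bearing carbon next to a gem-dimethyl carbon, and a quaternary carbon with methyl and chain. The two stereo-arrays are insulated by the chain, so each half has to be made as a single enantiomer on its own. Fragile groups are the aryl hydrogen sulfate (acid-labile, installed last), the electron-rich hydroquinone and two tertiary alcohols. The real difficulty is the run C9a–C5a–C6: a seven-membered ether trans-fused to a quaternary carbon that sits next to a tertiary carbinol whose hydroxyl is anti to the angular methyl, the face a carbon nucleophile would itself choose on the corresponding ketone. The key step uses the fact that O1–C2(Me2)–C3 plus C9a of the oxepane are a latent 2,2-dimethylfuran-3(2H)-one. Its two enone carbons each need one bond, to C5a and to C5, and a tethered isopropenyl group can supply both in a [2+2] photocycloaddition. Release of the cyclobutane strain then expands the five-membered ring to the oxepane.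

## Logic of the disconnections

55 ⇐ 54 ⇐ 53. The S–O bond of the sulfate and the two Si–O bonds are cut first, because the sulfate tolerates neither acid nor most of the preceding chemistry. This leaves a phenol as the only nucleophilic oxygen next to a hindered tertiary alcohol, so the forward sulfation only has to distinguish phenol from tertiary carbinol.

53 ⇐ 52 ⇐ 24 + 50. The third C–C bond of the chain (counted from C6) is cut as an alkene. This splits the molecule into halves of similar size and places the carbonyl partner on a non-enolisable aldehyde. One hydrogenation must then saturate this alkene and the ring alkene of the eastern half and free the phenol.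

24 ⇐ 23 ⇐ 22 ⇐ 21 ⇐ 20. The bond between the first and second chain carbons is cut back to a spiro-epoxide. The C6–O bond is therefore never made by carbon addition to a ketone, which would put the chain on the wrong face. The forward step needs an SN2 opening at a neopentyl-like CH2.

20 ⇐ 19 ⇐ 18. The epoxide C–O bond is traced to an exocyclic alkene and that to a ketone. Oxygen then arrives from the face opposite the axial angular methyl, which is the configuration required.

18 ⇐ 17 ⇐ 16 ⇐ 15 ⇐ 14 ⇐ 13. These are functional-group changes only: the C6 carbinol is unmasked and oxidised, and the C3 ketone left by the ring expansion is removed. The demand is that the two oxygens stay differentiated, which the silyl ether on C6 ensures.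

13 ⇐ 11. The C4–C9a bond is reconnected, which contracts the oxepanone to a furanone fused to a cyclobutane. The forward step must break exactly this donor–acceptor bond and deliver hydride to C9a anti to the angular methyl.

11 ⇐ 10 (key disconnection). The bonds C9a–C5a and C4–C5 are cut, opening ring A and the cyclobutane. The congested quaternary carbon then comes from an unhindered 1,1-disubstituted alkene and three stereocentres come from two on the tether. The forward step needs straight regiochemistry and one alkene face.

10 ⇐ 8 + 7, then 7 ⇐ 6 ⇐ 5 ⇐ 4 ⇐ 1 + 2. The CH2–CH2 bond next to the furanone is cut to a γ-metalated furanone and a primary iodide. The iodide is traced to a syn aldol between a propionate and an enal. This matters because only the syn pair can later be diequatorial in the photocycloaddition chair, so an unselective vinyl-metal addition to an α-methyl aldehyde would not serve. The forward aldol must set both centres absolutely.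

50 ⇐ 49 ⇐ 48 ⇐ 46. The methyl on the quaternary carbon of the bicycle is cut, so that centre comes from an ester enolate. The ester carbon becomes the fourth chain carbon. Alkylation has to occur anti to the gem-dimethyl bridge.

46 ⇐ 45 ⇐ 40 + 43, with 43 ⇐ 41. Both bonds of the ester-bearing bridge are cut in a Diels–Alder sense. The diene oxygen becomes the bridgehead oxygen and no extra ketone is created. A nitro group, later lost as nitrous acid, must enforce the orientation that places the ester next to the CH bridgehead.

40 ⇐ 39 ⇐ 38 ⇐ 37 ⇐ 35 ⇐ 34 ⇐ 32 + 28, with 32 ⇐ 29 + 30 and 28 ⇐ 27 ⇐ 26 ⇐ 25. The ring alkene is cut by metathesis and the benzylic C–C bond by auxiliary-controlled enolate alkylation. The single stereocentre of the diene, which later directs the cycloaddition face, thus comes from a commercial oxazolidinone, and the differentiated hydroquinone comes from a commercial salicylaldehyde.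

## Other disconnections considered

Alternative 1: The cut lies in the bicyclooctane: the bond from the bridgehead carbinol to its CH2 neighbour and the bond from the CH bridgehead to the carbon that becomes quaternary. In the forward step the cross-conjugated lithium dienolate of α′-alkoxy enone A1 adds to methyl acrylate and the ester enolate closes onto the enone β-carbon to give A2.
- In favour: one operation builds the bicycle, three stereocentres and the bridgehead oxygen, with the arylmethyl group already present. The orientation follows from the polarity of the partners, so no control group has to be removed afterwards. On this point it is better than the chosen plan, which needs a nitro group, an elimination and a conjugate reduction between 40 and 46.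
- Against: it does nothing for the oxepane/ring A half, where the vicinal fully substituted carbons sit. It leaves a ketone on the two-carbon bridge that must be removed before the ester can be methylated. A1 needs an enantioselective introduction of the arylmethyl group β to the carbonyl. The bridgehead acetal needs acid before the sulfate can be installed.
- Comparison: both plans form the same two bonds of the bicycle, one by a stepwise anionic route and the other by a concerted cycloaddition. Step economy in the eastern half is about equal, since ketone removal balances nitro removal. As the centre of the synthesis it is weaker, because the harder western problem stays open.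

Alternative 2: The cut removes the O–CMe2 bond of the oxepane and the bond between the angular carbon and the neighbouring ring A carbon, which opens both rings to the acyclic bis-epoxide A3. In the forward step BF3·OEt2 opens the terminal epoxide at its tertiary carbon, the inner epoxide oxygen captures it, and the β-keto ester enol attacks the epoxonium ion at the methyl-bearing carbon to give A4.
- In favour: both rings, the trans fusion and the angular centre form in one step from a chain whose stereochemistry comes from two catalytic epoxidations. The anti opening is stereospecific and no photochemical equipment is needed. On rings per step it is better than the chosen plan, and on delivering the trans fusion it is its equal.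
- Against: the epoxonium ion can also close a six-membered ether, and the enol must attack the more hindered carbon. A4 carries a surplus secondary hydroxyl beside the gem-dimethyl carbon, a ketone where the secondary methyl must be set, and an ester on the carbon that must become the chain-bearing tertiary carbinol. The post-processing is therefore long.
- Comparison: it forms the O–CMe2 bond that the chosen plan buys ready-made in 8. The mechanism is a cationic relay in place of a triplet biradical. It is shorter up to the bicycle and longer after it.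

Alternative 3: The cut removes the ring oxygen at the ring fusion, so the oxepane becomes the seven-membered lactone A6, made from the trans-decalone A5. In the forward step a peracid inserts oxygen between the carbonyl carbon and the ring-fusion methine, which migrates with retention.
- In favour: every step is established chemistry. The decalone derives from the Wieland–Miescher ketone, available in either enantiomeric form, with the angular methyl and the C6 oxygen in place. The trans fusion is inherited rather than created. On reliability and scale (no dilute photolysis, no unproven fragmentation) it is better than the chosen plan.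
- Against: the carbonyl must first be transposed to the carbon next to the ring fusion. The lactone carbonyl must be turned into the gem-dimethyl ether carbon, which means two methyl additions and re-closure of a seven-membered ether, the thermal closure the chosen plan avoids. The ring A methyl is also still missing.
- Comparison: the alternative makes a C–O bond where the chosen plan makes C–C bonds. A concerted 1,2-shift replaces a photocycloaddition. Step economy is clearly worse, while predictability is equal or better.

Key step: step 6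

Assumption: the aryl hydrogen sulfate is carried and stored as its sodium salt and the free acid drawn for the target is released only in the last operation; compounds 1, 2, 8, 25, 29, 30 and 41 are taken as commercial. Abbreviation used in names: ArCH2 = [5-(benzyloxy)-2-(triisopropylsilyloxy)phenyl]methyl.

## Route

Step 1
Reactants: 1 (R)-4-benzyl-3-propionyloxazolidin-2-one; 2 methacrolein
Product: 4 (R)-4-benzyl-3-[(2R,3R)-3-hydroxy-2,4-dimethylpent-4-enoyl]oxazolidin-2-one, via dibutylboron Z-enolate 3 (not isolated)
Conditions: Bu2BOTf, i-Pr2NEt, CH2Cl2, 0 °C; 2, −78 → 0 °C; then pH 7 buffer, MeOH, H2O2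
Reagents that add atoms: none
Why: Evans syn aldol; the Z-boron enolate reacts through a closed chair transition state on the face away from the benzyl group of the auxiliary, which should set both new centres (2R,3R) with methyl and hydroxyl syn.

Step 2
Reactants: 4 (R)-4-benzyl-3-[(2R,3R)-3-hydroxy-2,4-dimethylpent-4-enoyl]oxazolidin-2-one
Product: 5 (R)-4-benzyl-3-[(2R,3R)-3-(tert-butyldimethylsilyloxy)-2,4-dimethylpent-4-enoyl]oxazolidin-2-one
Conditions: TBSOTf, 2,6-lutidine, CH2Cl2, 0 °C
Reagents that add atoms: tert-butyldimethylsilyl triflate, CC(C)(C)[Si](C)(C)OS(=O)(=O)C(F)(F)F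
Why: Silylation of a secondary allylic alcohol with a silyl triflate and a hindered base; the bulky ether is the later equatorial anchor and tolerates base, light and hydride.

Step 3
Reactants: 5 (R)-4-benzyl-3-[(2R,3R)-3-(tert-butyldimethylsilyloxy)-2,4-dimethylpent-4-enoyl]oxazolidin-2-one
Product: 6 (2S,3R)-3-(tert-butyldimethylsilyloxy)-2,4-dimethylpent-4-en-1-ol
Conditions: LiBH4, MeOH (1 equiv), THF, 0 °C → rt
Reagents that add atoms: none
Why: Reductive cleavage of the N-acyl oxazolidinone at the exocyclic carbonyl should free the primary alcohol without epimerising the α-centre; the descriptor changes only because the priorities change.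

Step 4
Reactants: 6 (2S,3R)-3-(tert-butyldimethylsilyloxy)-2,4-dimethylpent-4-en-1-ol
Product: 7 tert-butyl{[(3R,4R)-5-iodo-2,4-dimethylpent-1-en-3-yl]oxy}dimethylsilane
Conditions: I2, PPh3, imidazole, CH2Cl2, 0 °C → rt
Reagents that add atoms: iodine, II
Why: Appel-type iodination of the primary alcohol; no stereocentre is touched.

Step 5
Reactants: 8 2,2,5-trimethylfuran-3(2H)-one; 7 tert-butyl{[(3R,4R)-5-iodo-2,4-dimethylpent-1-en-3-yl]oxy}dimethylsilane
Product: 10 5-[(3S,4R)-4-(tert-butyldimethylsilyloxy)-3,5-dimethylhex-5-en-1-yl]-2,2-dimethylfuran-3(2H)-one, via lithium dienolate 9 (not isolated)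
Conditions: 8 (1.5 equiv), LDA, THF, −78 °C; then 7, HMPA, −78 → −20 °C
Reagents that add atoms: none
Why: γ-Alkylation of a vinylogous ester; the furanone has no α′ hydrogen, so LDA removes a proton of the 5-methyl group and the extended enolate should alkylate at that carbon with return of the conjugated ring. HMPA and an excess of the cheap dienolate are meant to outrun elimination of the β-branched iodide.

Step 6
Reactants: 10 5-[(3S,4R)-4-(tert-butyldimethylsilyloxy)-3,5-dimethylhex-5-en-1-yl]-2,2-dimethylfuran-3(2H)-one
Product: 11 tricyclic photoadduct: 3,3-dimethyl-2-oxabicyclo[3.2.0]heptan-4-one whose cyclobutane is cis-fused to ring A (ring A carries the equatorial C-methyl, the equatorial silyloxy group and the angular methyl anti to the C-methyl)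
Conditions: hν (350 nm lamps, Pyrex), degassed MeCN (0.01 M), 20 °C
Reagents that add atoms: none
Why: Intramolecular enone–alkene [2+2] photocycloaddition of a cyclic vinylogous ester, the first half of a de Mayo-type two-carbon ring expansion and a known reaction type. The triplet furanone bonds through its β-carbon C5 to the internal alkene carbon in a 6-exo-trig closure that forms ring A; the 1,4-biradical (α-keto radical at C4, primary radical at the former =CH2) then collapses by radical coupling to the cyclobutane. The angular carbon and C5 are set in that first bond: the four-atom tether adopts a chair in which the C-methyl and the silyloxy group are both equatorial, the alkene lies with its methylene pointing away from the ring and its methyl axial, so the angular methyl ends up anti to the ring A methyl. C5 follows because a cyclobutane can only be cis-fused to ring A, so the furanone C4 must take the axial site next to the equatorial methylene, and the C4–H centre is fixed by the cis fusion of cyclobutane and five-membered ring. The step needs straight rather than crossed regiochemistry, which the preference for closing a six-membered ring first should secure, and one alkene face, which the diequatorial chair should secure; only the syn-configured precursor can adopt it, since an axial silyloxy group would be 1,3-diaxial to the incoming furanone carbon. Irradiation above 300 nm through Pyrex keeps the product ketone from secondary cleavage.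

Step 7
Reactants: 11 tricyclic photoadduct
Product: 13 (5aR,6R,7S,9aS)-6-(tert-butyldimethylsilyloxy)-2,2,5a,7-tetramethyloctahydro-1-benzoxepin-3(2H)-one, via trimethylsilyl enol ether 12 (not isolated)
Conditions: TMSOTf (1.2 equiv), Et3SiH (3 equiv), CH2Cl2, −78 → −40 °C; then K2CO3, MeOH, 0 °C
Reagents that add atoms: none
Why: Proposed new method: the C4–C5 cyclobutane bond is flanked by the ring oxygen (donor) and the ketone (acceptor), so O-silylation of the ketone should trigger strain-driven heterolysis to a silyl enol ether and a seven-membered oxocarbenium ion, which Et3SiH reduces by axial attack anti to the angular methyl to give the trans fusion; the closest known reaction types are the Lewis-acid opening of alkoxy-substituted donor–acceptor cyclobutanes, the retro-aldol half of the de Mayo reaction and the Et3SiH/TMSOTf reduction of cyclic oxocarbenium ions to trans-fused oxepanes.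

Step 8
Reactants: 13 (5aR,6R,7S,9aS)-6-(tert-butyldimethylsilyloxy)-2,2,5a,7-tetramethyloctahydro-1-benzoxepin-3(2H)-one
Product: 14 (5aR,6R,7S,9aS)-6-(tert-butyldimethylsilyloxy)-2,2,5a,7-tetramethyldecahydro-1-benzoxepin-3-ol (C3 epimers)
Conditions: NaBH4, MeOH, 0 °C → rt
Reagents that add atoms: none
Why: Borohydride reduction of the ketone; the new carbinol configuration is irrelevant because this oxygen is removed.

Step 9
Reactants: 14 (5aR,6R,7S,9aS)-6-(tert-butyldimethylsilyloxy)-2,2,5a,7-tetramethyldecahydro-1-benzoxepin-3-ol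
Product: 15 O-phenyl thionocarbonate of 14
Conditions: PhOC(S)Cl, pyridine, DMAP (cat.), CH2Cl2, rt
Reagents that add atoms: O-phenyl chlorothionoformate, S=C(Cl)Oc1ccccc1
Why: Acylation of the hindered secondary alcohol with a thionoformate under DMAP catalysis gives the radical precursor for deoxygenation.

Step 10
Reactants: 15 O-phenyl thionocarbonate of 14
Product: 16 tert-butyldimethyl{[(5aR,6R,7S,9aS)-2,2,5a,7-tetramethyldecahydro-1-benzoxepin-6-yl]oxy}silane
Conditions: Bu3SnH, AIBN (cat.), toluene, 110 °C
Reagents that add atoms: none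
Why: Barton–McCombie deoxygenation; the secondary radical is reduced by the stannane, and the ether oxygen on the neighbouring carbon is not a radical leaving group, so the oxepane should stay intact.

Step 11
Reactants: 16 tert-butyldimethyl{[(5aR,6R,7S,9aS)-2,2,5a,7-tetramethyldecahydro-1-benzoxepin-6-yl]oxy}silane
Product: 17 (5aS,6R,7S,9aS)-2,2,5a,7-tetramethyldecahydro-1-benzoxepin-6-ol
Conditions: TBAF, THF, 60 °C
Reagents that add atoms: none
Why: Fluoride cleavage of the hindered secondary silyl ether; nothing else in the molecule responds to fluoride.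

Step 12
Reactants: 17 (5aS,6R,7S,9aS)-2,2,5a,7-tetramethyldecahydro-1-benzoxepin-6-ol
Product: 18 (5aR,7S,9aS)-2,2,5a,7-tetramethyloctahydro-1-benzoxepin-6(2H)-one
Conditions: Dess–Martin periodinane, NaHCO3, CH2Cl2, rt
Reagents that add atoms: none
Why: Dess–Martin oxidation of the hindered secondary alcohol under buffered, non-epimerising conditions.

Step 13
Reactants: 18 (5aR,7S,9aS)-2,2,5a,7-tetramethyloctahydro-1-benzoxepin-6(2H)-one
Product: 19 (5aS,7S,9aS)-2,2,5a,7-tetramethyl-6-methylidenedecahydro-1-benzoxepine
Conditions: Ph3PCH3Br, KOt-Bu, toluene, 90 °C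
Reagents that add atoms: methyltriphenylphosphonium bromide, C[P+](c1ccccc1)(c1ccccc1)c1ccccc1.[Br-]
Why: Wittig methylenation with the ylide in hot toluene, conditions suited to α-quaternary ketones; the C7 methyl is already equatorial and therefore in its more stable position, so reversible enolisation cannot scramble it.

Step 14
Reactants: 19 (5aS,7S,9aS)-2,2,5a,7-tetramethyl-6-methylidenedecahydro-1-benzoxepine
Product: 20 spiro-epoxide of 19 at C6 (epoxide oxygen axial and anti to the angular methyl; 5aR,6S,7S,9aS)
Conditions: mCPBA, NaHCO3, CH2Cl2, 0 °C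
Reagents that add atoms: 3-chloroperoxybenzoic acid, OOC(=O)c1cccc(Cl)c1
Why: Prilezhaev epoxidation; the peracid should approach the exocyclic alkene from the face opposite the axial angular methyl on the neighbouring carbon, which places the oxygen where the tertiary hydroxyl of the target must be.

Step 15
Reactants: 20 spiro-epoxide
Product: 21 (5aR,6S,7S,9aS)-2,2,5a,7-tetramethyl-6-(prop-2-en-1-yl)decahydro-1-benzoxepin-6-ol
Conditions: CH2=CHMgBr (4 equiv), CuI (10 mol%), THF, −30 → 0 °C
Reagents that add atoms: vinylmagnesium bromide, C=C[Mg]Br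
Why: Copper-catalysed SN2 opening of the 2,2-disubstituted epoxide at its CH2 by a Grignard reagent; the C–O bond at the quaternary carbinol carbon is not touched, so its configuration is retained.

Step 16
Reactants: 21 (5aR,6S,7S,9aS)-2,2,5a,7-tetramethyl-6-(prop-2-en-1-yl)decahydro-1-benzoxepin-6-ol
Product: 22 (5aR,6S,7S,9aS)-6-(3-hydroxypropyl)-2,2,5a,7-tetramethyldecahydro-1-benzoxepin-6-ol
Conditions: 9-BBN (2.5 equiv), THF, rt; then NaOH, H2O2, 0 °C
Reagents that add atoms: hydrogen peroxide, OO
Why: Anti-Markovnikov hydroboration–oxidation of the terminal alkene; the tertiary hydroxyl only consumes one equivalent of the borane.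

Step 17
Reactants: 22 (5aR,6S,7S,9aS)-6-(3-hydroxypropyl)-2,2,5a,7-tetramethyldecahydro-1-benzoxepin-6-ol
Product: 23 (5aR,6S,7S,9aS)-2,2,5a,7-tetramethyl-6-{3-[(1-phenyl-1H-tetrazol-5-yl)sulfanyl]propyl}decahydro-1-benzoxepin-6-ol
Conditions: 1-phenyl-1H-tetrazole-5-thiol, PPh3, DIAD, THF, 0 °C → rt
Reagents that add atoms: 1-phenyl-1H-tetrazole-5-thiol, Sc1nnnn1-c1ccccc1
Why: Mitsunobu thioetherification; the acidic thiol is alkylated by the activated primary alcohol far faster than the hindered tertiary hydroxyl can close a tetrahydrofuran.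

Step 18
Reactants: 23 (5aR,6S,7S,9aS)-2,2,5a,7-tetramethyl-6-{3-[(1-phenyl-1H-tetrazol-5-yl)sulfanyl]propyl}decahydro-1-benzoxepin-6-ol
Product: 24 (5aR,6S,7S,9aS)-2,2,5a,7-tetramethyl-6-{3-[(1-phenyl-1H-tetrazol-5-yl)sulfonyl]propyl}decahydro-1-benzoxepin-6-ol
Conditions: (NH4)6Mo7O24·4H2O (10 mol%), 30% H2O2, EtOH, rt
Reagents that add atoms: hydrogen peroxide, OO
Why: Molybdate-catalysed peroxide oxidation of sulfide to sulfone; ether and tertiary alcohol are inert.

Step 19
Reactants: 25 5-(benzyloxy)-2-hydroxybenzaldehyde
Product: 26 5-(benzyloxy)-2-(triisopropylsilyloxy)benzaldehyde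
Conditions: TIPSOTf, Et3N, CH2Cl2, 0 °C
Reagents that add atoms: triisopropylsilyl triflate, CC(C)[Si](C(C)C)(C(C)C)OS(=O)(=O)C(F)(F)F
Why: Silylation of the hydrogen-bonded phenol with a silyl triflate; the ortho-flanked triisopropylsilyl ether is the most base-stable common aryl silyl ether and is kept to the last step, while the benzyl ether marks the oxygen to be sulfated.

Step 20
Reactants: 26 5-(benzyloxy)-2-(triisopropylsilyloxy)benzaldehyde
Product: 27 [5-(benzyloxy)-2-(triisopropylsilyloxy)phenyl]methanol
Conditions: NaBH4, THF/MeOH, −20 °C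
Reagents that add atoms: none
Why: Borohydride reduction of the aldehyde, run cold to limit aryl-to-benzyl silyl migration.

Step 21
Reactants: 27 [5-(benzyloxy)-2-(triisopropylsilyloxy)phenyl]methanol
Product: 28 [4-(benzyloxy)-2-(bromomethyl)phenoxy]triisopropylsilane
Conditions: CBr4, PPh3, CH2Cl2, 0 °C
Reagents that add atoms: tetrabromomethane, BrC(Br)(Br)Br
Why: Appel bromination under neutral conditions; the electron-rich benzylic bromide is used at once.

Step 22
Reactants: 29 3,3-dimethylpent-4-enoic acid; 30 (S)-4-benzyloxazolidin-2-one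
Product: 32 (S)-4-benzyl-3-(3,3-dimethylpent-4-enoyl)oxazolidin-2-one, via mixed pivalic anhydride 31 (not isolated)
Conditions: PivCl, Et3N, THF, −20 °C; then 30, LiCl, rt
Reagents that add atoms: none
Why: N-Acylation of the oxazolidinone through the mixed anhydride with LiCl/Et3N activation.

Step 23
Reactants: 32 (S)-4-benzyl-3-(3,3-dimethylpent-4-enoyl)oxazolidin-2-one; 28 [4-(benzyloxy)-2-(bromomethyl)phenoxy]triisopropylsilane
Product: 34 (S)-4-benzyl-3-[(2S)-2-(ArCH2)-3,3-dimethylpent-4-enoyl]oxazolidin-2-one, via sodium Z-enolate 33 (not isolated)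
Conditions: NaHMDS, THF, −78 °C; then 28, −78 → −30 °C
Reagents that add atoms: none
Why: Evans alkylation; the chelated Z-enolate is benzylated on the face opposite the benzyl group of the auxiliary, which should give the S-configured α-centre (the tert-alkyl group outranks the arylmethyl group).

Step 24
Reactants: 34 (S)-4-benzyl-3-[(2S)-2-(ArCH2)-3,3-dimethylpent-4-enoyl]oxazolidin-2-one
Product: 35 (2S)-2-(ArCH2)-3,3-dimethylpent-4-enoic acid
Conditions: LiOH, H2O2, THF/H2O, 0 °C; then Na2SO3; HCl to pH 3
Reagents that add atoms: hydrogen peroxide, OO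
Why: Hydroperoxide hydrolysis attacks the exocyclic carbonyl even of hindered N-acyl oxazolidinones; the cold, short exposure should spare the hindered aryl silyl ether.

Step 25
Reactants: 35 (2S)-2-(ArCH2)-3,3-dimethylpent-4-enoic acid
Product: 37 (2S)-2-(ArCH2)-N-methoxy-N,3,3-trimethylpent-4-enamide, via acid chloride 36 (not isolated)
Conditions: (COCl)2, DMF (cat.), CH2Cl2, 0 °C; then MeNHOMe·HCl, pyridine, 0 °C → rt
Reagents that add atoms: N,O-dimethylhydroxylamine hydrochloride, CNOC.Cl
Why: Acid chloride formation and amidation to the Weinreb amide; the α-hydrogen beside the quaternary carbon is too shielded for ketene formation, so the stereocentre should hold.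

Step 26
Reactants: 37 (2S)-2-(ArCH2)-N-methoxy-N,3,3-trimethylpent-4-enamide
Product: 38 (5S)-5-(ArCH2)-6,6-dimethylocta-1,7-dien-4-one
Conditions: CH2=CHCH2MgBr, THF, −78 → 0 °C; cold NH4Cl quench
Reagents that add atoms: allylmagnesium bromide, C=CC[Mg]Br
Why: Weinreb ketone synthesis; the chelated tetrahedral intermediate prevents over-addition and the β,γ-unsaturated ketone is released only on cold quench.

Step 27
Reactants: 38 (5S)-5-(ArCH2)-6,6-dimethylocta-1,7-dien-4-one
Product: 39 (6S)-6-(ArCH2)-5,5-dimethylcyclohex-3-en-1-one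
Conditions: second-generation Grubbs catalyst RuCl2(=CHPh)(PCy3)(H2IMes) (5 mol%), 2,6-dichloro-1,4-benzoquinone (10 mol%), CH2Cl2, 40 °C
Reagents that add atoms: none
Why: Ring-closing metathesis of the allyl group and the neopentylic vinyl group, helped by the gem-dimethyl effect; the quinone additive suppresses ruthenium hydride isomerisation of the allyl ketone.

Step 28
Reactants: 39 (6S)-6-(ArCH2)-5,5-dimethylcyclohex-3-en-1-one
Product: 40 triethyl{[(6S)-6-(ArCH2)-5,5-dimethylcyclohexa-1,3-dien-1-yl]oxy}silane
Conditions: TESOTf, Et3N, CH2Cl2, −78 → 0 °C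
Reagents that add atoms: triethylsilyl triflate, CC[Si](CC)(CC)OS(=O)(=O)C(F)(F)F
Why: Soft enolisation removes the doubly activated hydrogen between carbonyl and alkene, so the conjugated 1-silyloxy-1,3-diene forms regiospecifically and the α′ stereocentre is not touched.

Step 29
Reactants: 41 methyl acrylate
Product: 43 methyl (E)-3-nitroacrylate, via methyl 2-iodo-3-nitropropanoate 42 (not isolated)
Conditions: I2, N2O4, Et2O, 0 °C; then NaOAc, Et2O, 0 °C → rt
Reagents that add atoms: dinitrogen tetroxide, O=[N+]([O-])[N+](=O)[O-]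
Why: Nitro-iodination of the acrylate followed by acetate-induced dehydroiodination gives the E-nitroalkene.

Step 30
Reactants: 40 triethyl{[(6S)-6-(ArCH2)-5,5-dimethylcyclohexa-1,3-dien-1-yl]oxy}silane; 43 methyl (E)-3-nitroacrylate
Product: 45 methyl 8-(ArCH2)-7,7-dimethyl-4-(triethylsilyloxy)bicyclo[2.2.2]octa-2,5-diene-2-carboxylate (ArCH2 syn to the C5=C6 bridge), via nitro ester cycloadduct 44 (not isolated)
Conditions: toluene, 0 °C → rt; then DBU, 0 °C → rt
Reagents that add atoms: none
Why: Diels–Alder reaction; the nitro group dictates the orientation (nitro-bearing carbon to the silyloxy terminus), the dienophile adds anti to the arylmethyl group, and DBU then removes nitrous acid by an E1cB elimination. The ester thus ends on the carbon next to the CH bridgehead, which a plain acrylate would not give, and the diene oxygen becomes the bridgehead oxygen.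

Step 31
Reactants: 45 methyl 8-(ArCH2)-7,7-dimethyl-4-(triethylsilyloxy)bicyclo[2.2.2]octa-2,5-diene-2-carboxylate
Product: 46 methyl 8-(ArCH2)-7,7-dimethyl-4-(triethylsilyloxy)bicyclo[2.2.2]oct-5-ene-2-carboxylate (C2 epimers)
Conditions: [(Ph3P)CuH]6 (0.4 equiv), degassed H2O (5 equiv), THF, rt
Reagents that add atoms: none
Why: Copper hydride conjugate reduction of the unsaturated ester, a polar process that leaves the isolated alkene, the benzyl ether and both silyl ethers alone.

Step 32
Reactants: 46 methyl 8-(ArCH2)-7,7-dimethyl-4-(triethylsilyloxy)bicyclo[2.2.2]oct-5-ene-2-carboxylate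
Product: 48 methyl 8-(ArCH2)-2,7,7-trimethyl-4-(triethylsilyloxy)bicyclo[2.2.2]oct-5-ene-2-carboxylate (2-methyl syn to the C5=C6 bridge), via lithium ester enolate 47 (not isolated)
Conditions: LDA, THF, −78 °C; then MeI, HMPA, −78 → −20 °C
Reagents that add atoms: iodomethane, CI
Why: Ester enolate alkylation; iodomethane should approach the planar enolate carbon from the side of the etheno bridge, away from the gem-dimethyl bridge, which puts the methyl syn to that bridge and the ester toward the gem-dimethyl carbon as the target requires.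

Step 33
Reactants: 48 methyl 8-(ArCH2)-2,7,7-trimethyl-4-(triethylsilyloxy)bicyclo[2.2.2]oct-5-ene-2-carboxylate
Product: 49 [8-(ArCH2)-2,7,7-trimethyl-4-(triethylsilyloxy)bicyclo[2.2.2]oct-5-en-2-yl]methanol
Conditions: DIBAL-H (3 equiv), CH2Cl2, −78 → 0 °C; Rochelle salt
Reagents that add atoms: none
Why: Hydride reduction of the hindered ester to the neopentylic alcohol with a reagent that leaves aryl silyl ethers intact.

Step 34
Reactants: 49 [8-(ArCH2)-2,7,7-trimethyl-4-(triethylsilyloxy)bicyclo[2.2.2]oct-5-en-2-yl]methanol
Product: 50 8-(ArCH2)-2,7,7-trimethyl-4-(triethylsilyloxy)bicyclo[2.2.2]oct-5-ene-2-carbaldehyde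
Conditions: Dess–Martin periodinane, NaHCO3, CH2Cl2, rt
Reagents that add atoms: none
Why: Dess–Martin oxidation to a non-enolisable aldehyde.

Step 35
Reactants: 24 (5aR,6S,7S,9aS)-2,2,5a,7-tetramethyl-6-{3-[(1-phenyl-1H-tetrazol-5-yl)sulfonyl]propyl}decahydro-1-benzoxepin-6-ol; 50 8-(ArCH2)-2,7,7-trimethyl-4-(triethylsilyloxy)bicyclo[2.2.2]oct-5-ene-2-carbaldehyde
Product: 52 coupled alkene (C6 of the benzoxepinol linked through CH2CH2CH=CH to C2 of the bicyclooctene; alkene isomers), via dipotassium sulfonyl carbanion 51 (not isolated)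
Conditions: KHMDS (2.2 equiv), DME, −60 °C; then 50, −60 °C → rt
Reagents that add atoms: none
Why: Julia–Kocienski olefination; the metalated tetrazolyl sulfone adds to the non-enolisable aldehyde and the adduct collapses by Smiles rearrangement with loss of SO2. The alkene geometry is irrelevant because the bond is hydrogenated.

Step 36
Reactants: 52 coupled alkene
Product: 53 phenol with saturated chain and saturated bicyclo[2.2.2]octane (bridgehead OSiEt3 and aryl OSi(i-Pr)3 retained)
Conditions: H2 (3 atm), Pd(OH)2/C, EtOAc, rt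
Reagents that add atoms: none
Why: Catalytic hydrogenation saturates both alkenes and hydrogenolyses the benzyl ether in one operation; no stereocentre is created.

Step 37
Reactants: 53 phenol
Product: 54 sodium aryl sulfate of 53
Conditions: SO3·pyridine, pyridine, rt; then aq. NaHCO3
Reagents that add atoms: sulfur trioxide–pyridine complex, [O-]S(=O)(=O)[n+]1ccccc1; sodium hydrogencarbonate, OC(=O)[O-].[Na+]
Why: O-Sulfation of the only free phenol; the hindered tertiary alcohol should not compete under these mild conditions.

Step 38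
Reactants: 54 sodium aryl sulfate
Product: 55 target, 4-hydroxy-3-{[(1S,2S,4S,5R)-1-hydroxy-5-{4-[(5aR,6S,7S,9aS)-6-hydroxy-2,2,5a,7-tetramethyldecahydro-1-benzoxepin-6-yl]butyl}-3,3,5-trimethylbicyclo[2.2.2]octan-2-yl]methyl}phenyl hydrogen sulfate
Conditions: TBAF, THF, rt → 40 °C; then cold 0.5 M HCl, EtOAc/n-BuOH extraction
Reagents that add atoms: none
Why: Fluoride cleaves the aryl and the bridgehead silyl ethers; aryl sulfate monoesters are stable to fluoride and base, and a brief cold acidification gives the hydrogen sulfate.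

## Compound list

1 | (R)-4-benzyl-3-propionyloxazolidin-2-one | CCC(=O)N1C(=O)OC[C@H]1Cc1ccccc1 | starting material
2 | methacrolein | CC(=C)C=O | starting material
3 | dibutylboron Z-enolate of 1 | C/C=C(\OB(CCCC)CCCC)N1C(=O)OC[C@H]1Cc1ccccc1 | intermediate
4 | (R)-4-benzyl-3-[(2R,3R)-3-hydroxy-2,4-dimethylpent-4-enoyl]oxazolidin-2-one | O=C([C@H](C)[C@@H](O)C(C)=C)N1C(=O)OC[C@H]1Cc1ccccc1 | intermediate
5 | (R)-4-benzyl-3-[(2R,3R)-3-(tert-butyldimethylsilyloxy)-2,4-dimethylpent-4-enoyl]oxazolidin-2-one | O=C([C@H](C)[C@@H](O[Si](C)(C)C(C)(C)C)C(C)=C)N1C(=O)OC[C@H]1Cc1ccccc1 | intermediate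
6 | (2S,3R)-3-(tert-butyldimethylsilyloxy)-2,4-dimethylpent-4-en-1-ol | OC[C@H](C)[C@@H](O[Si](C)(C)C(C)(C)C)C(C)=C | intermediate
7 | tert-butyl{[(3R,4R)-5-iodo-2,4-dimethylpent-1-en-3-yl]oxy}dimethylsilane | IC[C@H](C)[C@@H](O[Si](C)(C)C(C)(C)C)C(C)=C | intermediate
8 | 2,2,5-trimethylfuran-3(2H)-one | CC1=CC(=O)C(C)(C)O1 | starting material
9 | lithium dienolate of 8 | [Li]OC1=CC(=C)OC1(C)C | intermediate
10 | 5-[(3S,4R)-4-(tert-butyldimethylsilyloxy)-3,5-dimethylhex-5-en-1-yl]-2,2-dimethylfuran-3(2H)-one | O=C1C=C(CC[C@H](C)[C@@H](O[Si](C)(C)C(C)(C)C)C(C)=C)OC1(C)C | intermediate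
11 | tricyclic photoadduct (oxabicyclo[3.2.0]heptanone cis-fused to ring A) | C[C@H]1CC[C@@]23OC(C)(C)C(=O)[C@@H]2C[C@@]3(C)[C@@H]1O[Si](C)(C)C(C)(C)C | intermediate
12 | trimethylsilyl enol ether of 13 | C[C@H]1CC[C@@H]2OC(C)(C)C(O[Si](C)(C)C)=CC[C@@]2(C)[C@@H]1O[Si](C)(C)C(C)(C)C | intermediate
13 | (5aR,6R,7S,9aS)-6-(tert-butyldimethylsilyloxy)-2,2,5a,7-tetramethyloctahydro-1-benzoxepin-3(2H)-one | C[C@H]1CC[C@@H]2OC(C)(C)C(=O)CC[C@@]2(C)[C@@H]1O[Si](C)(C)C(C)(C)C | intermediate
14 | (5aR,6R,7S,9aS)-6-(tert-butyldimethylsilyloxy)-2,2,5a,7-tetramethyldecahydro-1-benzoxepin-3-ol (C3 epimers) | C[C@H]1CC[C@@H]2OC(C)(C)C(O)CC[C@@]2(C)[C@@H]1O[Si](C)(C)C(C)(C)C | intermediate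
15 | O-phenyl thionocarbonate of 14 | C[C@H]1CC[C@@H]2OC(C)(C)C(OC(=S)Oc3ccccc3)CC[C@@]2(C)[C@@H]1O[Si](C)(C)C(C)(C)C | intermediate
16 | tert-butyldimethyl{[(5aR,6R,7S,9aS)-2,2,5a,7-tetramethyldecahydro-1-benzoxepin-6-yl]oxy}silane | C[C@H]1CC[C@@H]2OC(C)(C)CCC[C@@]2(C)[C@@H]1O[Si](C)(C)C(C)(C)C | intermediate
17 | (5aS,6R,7S,9aS)-2,2,5a,7-tetramethyldecahydro-1-benzoxepin-6-ol | C[C@H]1CC[C@@H]2OC(C)(C)CCC[C@@]2(C)[C@@H]1O | intermediate
18 | (5aR,7S,9aS)-2,2,5a,7-tetramethyloctahydro-1-benzoxepin-6(2H)-one | C[C@H]1CC[C@@H]2OC(C)(C)CCC[C@@]2(C)C1=O | intermediate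
19 | (5aS,7S,9aS)-2,2,5a,7-tetramethyl-6-methylidenedecahydro-1-benzoxepine | C[C@H]1CC[C@@H]2OC(C)(C)CCC[C@@]2(C)C1=C | intermediate
20 | spiro-epoxide at C6 (oxygen anti to the angular methyl) | C[C@H]1CC[C@@H]2OC(C)(C)CCC[C@@]2(C)[C@]13CO3 | intermediate
21 | (5aR,6S,7S,9aS)-2,2,5a,7-tetramethyl-6-(prop-2-en-1-yl)decahydro-1-benzoxepin-6-ol | C[C@H]1CC[C@@H]2OC(C)(C)CCC[C@@]2(C)[C@]1(O)CC=C | intermediate
22 | (5aR,6S,7S,9aS)-6-(3-hydroxypropyl)-2,2,5a,7-tetramethyldecahydro-1-benzoxepin-6-ol | C[C@H]1CC[C@@H]2OC(C)(C)CCC[C@@]2(C)[C@]1(O)CCCO | intermediate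
23 | tetrazolyl sulfide of 22 | C[C@H]1CC[C@@H]2OC(C)(C)CCC[C@@]2(C)[C@]1(O)CCCSc1nnnn1-c1ccccc1 | intermediate
24 | tetrazolyl sulfone of 22 | C[C@H]1CC[C@@H]2OC(C)(C)CCC[C@@]2(C)[C@]1(O)CCCS(=O)(=O)c1nnnn1-c1ccccc1 | intermediate
25 | 5-(benzyloxy)-2-hydroxybenzaldehyde | O=Cc1cc(OCc2ccccc2)ccc1O | starting material
26 | 5-(benzyloxy)-2-(triisopropylsilyloxy)benzaldehyde | O=Cc1cc(OCc2ccccc2)ccc1O[Si](C(C)C)(C(C)C)C(C)C | intermediate
27 | [5-(benzyloxy)-2-(triisopropylsilyloxy)phenyl]methanol | OCc1cc(OCc2ccccc2)ccc1O[Si](C(C)C)(C(C)C)C(C)C | intermediate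
28 | [4-(benzyloxy)-2-(bromomethyl)phenoxy]triisopropylsilane | BrCc1cc(OCc2ccccc2)ccc1O[Si](C(C)C)(C(C)C)C(C)C | intermediate
29 | 3,3-dimethylpent-4-enoic acid | OC(=O)CC(C)(C)C=C | starting material
30 | (S)-4-benzyloxazolidin-2-one | O=C1OC[C@H](Cc2ccccc2)N1 | starting material
31 | 3,3-dimethylpent-4-enoic pivalic anhydride | C=CC(C)(C)CC(=O)OC(=O)C(C)(C)C | intermediate
32 | (S)-4-benzyl-3-(3,3-dimethylpent-4-enoyl)oxazolidin-2-one | C=CC(C)(C)CC(=O)N1C(=O)OC[C@@H]1Cc1ccccc1 | intermediate
33 | sodium Z-enolate of 32 | C=CC(C)(C)/C=C(\O[Na])N1C(=O)OC[C@@H]1Cc1ccccc1 | intermediate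
34 | (S)-4-benzyl-3-[(2S)-2-(ArCH2)-3,3-dimethylpent-4-enoyl]oxazolidin-2-one | C=CC(C)(C)[C@H](Cc1cc(OCc2ccccc2)ccc1O[Si](C(C)C)(C(C)C)C(C)C)C(=O)N1C(=O)OC[C@@H]1Cc1ccccc1 | intermediate
35 | (2S)-2-(ArCH2)-3,3-dimethylpent-4-enoic acid | C=CC(C)(C)[C@H](Cc1cc(OCc2ccccc2)ccc1O[Si](C(C)C)(C(C)C)C(C)C)C(=O)O | intermediate
36 | (2S)-2-(ArCH2)-3,3-dimethylpent-4-enoyl chloride | C=CC(C)(C)[C@H](Cc1cc(OCc2ccccc2)ccc1O[Si](C(C)C)(C(C)C)C(C)C)C(Cl)=O | intermediate
37 | (2S)-2-(ArCH2)-N-methoxy-N,3,3-trimethylpent-4-enamide | C=CC(C)(C)[C@H](Cc1cc(OCc2ccccc2)ccc1O[Si](C(C)C)(C(C)C)C(C)C)C(=O)N(C)OC | intermediate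
38 | (5S)-5-(ArCH2)-6,6-dimethylocta-1,7-dien-4-one | C=CC(C)(C)[C@H](Cc1cc(OCc2ccccc2)ccc1O[Si](C(C)C)(C(C)C)C(C)C)C(=O)CC=C | intermediate
39 | (6S)-6-(ArCH2)-5,5-dimethylcyclohex-3-en-1-one | O=C1CC=CC(C)(C)[C@@H]1Cc1cc(OCc2ccccc2)ccc1O[Si](C(C)C)(C(C)C)C(C)C | intermediate
40 | triethyl{[(6S)-6-(ArCH2)-5,5-dimethylcyclohexa-1,3-dien-1-yl]oxy}silane | CC[Si](CC)(CC)OC1=CC=CC(C)(C)[C@@H]1Cc1cc(OCc2ccccc2)ccc1O[Si](C(C)C)(C(C)C)C(C)C | intermediate
41 | methyl acrylate | COC(=O)C=C | starting material
42 | methyl 2-iodo-3-nitropropanoate | COC(=O)C(I)C[N+](=O)[O-] | intermediate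
43 | methyl (E)-3-nitroacrylate | COC(=O)/C=C/[N+](=O)[O-] | intermediate
44 | nitro ester cycloadduct (nitro carbon next to the C–OSiEt3 bridgehead; nitro and ester carbons unassigned) | COC(=O)C1C([N+](=O)[O-])[C@@]2(O[Si](CC)(CC)CC)C=C[C@@H]1C(C)(C)[C@@H]2Cc1cc(OCc2ccccc2)ccc1O[Si](C(C)C)(C(C)C)C(C)C | intermediate
45 | methyl 8-(ArCH2)-7,7-dimethyl-4-(triethylsilyloxy)bicyclo[2.2.2]octa-2,5-diene-2-carboxylate | COC(=O)C1=C[C@@]2(O[Si](CC)(CC)CC)C=C[C@@H]1C(C)(C)[C@@H]2Cc1cc(OCc2ccccc2)ccc1O[Si](C(C)C)(C(C)C)C(C)C | intermediate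
46 | methyl 8-(ArCH2)-7,7-dimethyl-4-(triethylsilyloxy)bicyclo[2.2.2]oct-5-ene-2-carboxylate (C2 epimers) | COC(=O)C1C[C@@]2(O[Si](CC)(CC)CC)C=C[C@@H]1C(C)(C)[C@@H]2Cc1cc(OCc2ccccc2)ccc1O[Si](C(C)C)(C(C)C)C(C)C | intermediate
47 | lithium ester enolate of 46 | COC(O[Li])=C1C[C@@]2(O[Si](CC)(CC)CC)C=C[C@@H]1C(C)(C)[C@@H]2Cc1cc(OCc2ccccc2)ccc1O[Si](C(C)C)(C(C)C)C(C)C | intermediate
48 | methyl 8-(ArCH2)-2,7,7-trimethyl-4-(triethylsilyloxy)bicyclo[2.2.2]oct-5-ene-2-carboxylate | COC(=O)[C@]1(C)C[C@@]2(O[Si](CC)(CC)CC)C=C[C@@H]1C(C)(C)[C@@H]2Cc1cc(OCc2ccccc2)ccc1O[Si](C(C)C)(C(C)C)C(C)C | intermediate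
49 | [8-(ArCH2)-2,7,7-trimethyl-4-(triethylsilyloxy)bicyclo[2.2.2]oct-5-en-2-yl]methanol | OC[C@]1(C)C[C@@]2(O[Si](CC)(CC)CC)C=C[C@@H]1C(C)(C)[C@@H]2Cc1cc(OCc2ccccc2)ccc1O[Si](C(C)C)(C(C)C)C(C)C | intermediate
50 | 8-(ArCH2)-2,7,7-trimethyl-4-(triethylsilyloxy)bicyclo[2.2.2]oct-5-ene-2-carbaldehyde | O=C[C@]1(C)C[C@@]2(O[Si](CC)(CC)CC)C=C[C@@H]1C(C)(C)[C@@H]2Cc1cc(OCc2ccccc2)ccc1O[Si](C(C)C)(C(C)C)C(C)C | intermediate
51 | dipotassium alkoxide/sulfonyl carbanion of 24 | C[C@H]1CC[C@@H]2OC(C)(C)CCC[C@@]2(C)[C@]1([O-])CC[CH-]S(=O)(=O)c1nnnn1-c1ccccc1.[K+].[K+] | intermediate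
52 | coupled alkene (alkene isomers) | C[C@H]1CC[C@@H]2OC(C)(C)CCC[C@@]2(C)[C@]1(O)CCC=C[C@]1(C)C[C@@]2(O[Si](CC)(CC)CC)C=C[C@@H]1C(C)(C)[C@@H]2Cc1cc(OCc2ccccc2)ccc1O[Si](C(C)C)(C(C)C)C(C)C | intermediate
53 | saturated phenol | C[C@H]1CC[C@@H]2OC(C)(C)CCC[C@@]2(C)[C@]1(O)CCCC[C@]1(C)C[C@@]2(O[Si](CC)(CC)CC)CC[C@@H]1C(C)(C)[C@@H]2Cc1cc(O)ccc1O[Si](C(C)C)(C(C)C)C(C)C | intermediate
54 | sodium aryl sulfate of 53 | C[C@H]1CC[C@@H]2OC(C)(C)CCC[C@@]2(C)[C@]1(O)CCCC[C@]1(C)C[C@@]2(O[Si](CC)(CC)CC)CC[C@@H]1C(C)(C)[C@@H]2Cc1cc(OS(=O)(=O)[O-])ccc1O[Si](C(C)C)(C(C)C)C(C)C.[Na+] | intermediate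
55 | CNP0255133.1 | C[C@H]1CC[C@@H]2OC(C)(C)CCC[C@@]2(C)[C@]1(O)CCCC[C@]1(C)C[C@@]2(O)CC[C@@H]1C(C)(C)[C@@H]2Cc1cc(OS(=O)(=O)O)ccc1O | target

## Step count and least certain steps

Total step count: 38. Longest linear sequence: 22 steps (steps 1–18, then 35–38). The eastern branch (steps 19–21, 22–28, 29, 30–34) joins at step 35.

Step 7 (proposed new method). The most likely failures are that the ring-fusion bond does not ionise because its overlap with the carbonyl is poor in the five-membered ring, that the oxocarbenium ion loses a proton to an enol ether before hydride arrives, or that the silyl ether is lost. The fallback uses known radical chemistry, sets out from 11 and returns at 16. Borohydride reduction of 11 gives the tricyclic alcohol F1. 1,1′-Thiocarbonyldiimidazole converts it into the imidazole-1-carbothioate F2. Bu3SnH/AIBN under high dilution generates the cyclobutylcarbinyl radical, whose ring-fusion bond should cleave toward the tertiary α-alkoxy radical; hydrogen transfer anti to the angular methyl gives the oxepene F3. Hydrogenation over Pd/C gives 16. This is the photocycloaddition/cyclobutylcarbinyl radical fragmentation sequence, with deoxygenation built in.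

Step 6 (key step). The most likely failures are poor discrimination between the two cis-fused modes of addition, and hydrogen transfer within the 1,4-biradical in place of ring closure, because the first bond creates two adjacent fully substituted carbons. The fallback changes the chromophore and moves the ring-fusion stereocentre out of the photochemical step. It sets out from 10 and returns at 13. Aqueous LiOH opens the vinylogous ester to the open-chain hydroxy 1,3-diketone F4. F4 is irradiated as its hydrogen-bonded enol (classical de Mayo reaction). The cyclobutanol F5 is not isolated and undergoes retro-aldol cleavage to the 1,5-diketone F6, in which only the angular centre has been set by light. Et3SiH/TMSOTf reductive etherification of F6 (tertiary hydroxyl onto the ring ketone, axial hydride) closes the oxepane and gives 13.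

Step 5. Elimination of the β-branched iodide by the basic dienolate, or sluggish substitution, may dominate. The fallback replaces alkylation by carbonyl addition, sets out from 6 (with 8) and returns at 10. Dess–Martin oxidation of 6 gives the aldehyde F7. Addition of dienolate 9 at −78 °C (vinylogous aldol at the exocyclic carbon) gives the β-hydroxy adduct F8. Its O-phenyl thionocarbonate F9 is deoxygenated with Bu3SnH/AIBN to 10.

Step 15. Magnesium salts may rearrange the hindered epoxide to an aldehyde before substitution occurs, or the neopentyl-like CH2 may react too slowly. The fallback uses a small nucleophile free of Lewis acid, sets out from 20 and returns at 21. Lithium acetylide–ethylenediamine complex in DMSO opens the epoxide at CH2 to the homopropargylic alcohol F10. Semi-hydrogenation over Lindlar catalyst (Pd/CaCO3 poisoned with Pb(OAc)2, quinoline) gives 21.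

Step 35. Addition of the metalated sulfone to the very hindered aldehyde may be slow, so that the sulfone anion decomposes by self-condensation. The fallback is a phosphorus olefination, sets out from 22 (with 50) and returns at 52. I2/PPh3/imidazole gives the iodide F11, which is used at once to avoid closure to a tetrahydrofuran. PPh3 in MeCN gives the phosphonium iodide F12. Its oxido ylide (NaHMDS, 2 equiv) reacts with 50 to give 52 as the Z-rich alkene, which converges at step 36.

## Further compounds

F1 | step 7 | tricyclic alcohol from 11 (carbinol epimers) | C[C@H]1CC[C@@]23OC(C)(C)C(O)[C@@H]2C[C@@]3(C)[C@@H]1O[Si](C)(C)C(C)(C)C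
F2 | step 7 | imidazole-1-carbothioate of F1 | C[C@H]1CC[C@@]23OC(C)(C)C(OC(=S)n4ccnc4)[C@@H]2C[C@@]3(C)[C@@H]1O[Si](C)(C)C(C)(C)C
F3 | step 7 | trans-fused tetrahydrooxepine (C3=C4 alkene) | C[C@H]1CC[C@@H]2OC(C)(C)C=CC[C@@]2(C)[C@@H]1O[Si](C)(C)C(C)(C)C
F4 | step 6 | open-chain hydroxy 1,3-diketone from 10 | CC(C)(O)C(=O)CC(=O)CC[C@H](C)[C@@H](O[Si](C)(C)C(C)(C)C)C(C)=C
F5 | step 6 | cyclobutanol photoadduct (not isolated) | C[C@H]1CC[C@@]2(O)C(C(=O)C(C)(C)O)C[C@@]2(C)[C@@H]1O[Si](C)(C)C(C)(C)C
F6 | step 6 | ring A ketone with 4-hydroxy-4-methyl-3-oxopentyl side chain | C[C@H]1CCC(=O)[C@@](C)(CCC(=O)C(C)(C)O)[C@@H]1O[Si](C)(C)C(C)(C)C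
F7 | step 5 | (2R,3R)-3-(tert-butyldimethylsilyloxy)-2,4-dimethylpent-4-enal | O=C[C@H](C)[C@@H](O[Si](C)(C)C(C)(C)C)C(C)=C
F8 | step 5 | vinylogous aldol adduct (carbinol epimers) | O=C1C=C(CC(O)[C@H](C)[C@@H](O[Si](C)(C)C(C)(C)C)C(C)=C)OC1(C)C
F9 | step 5 | O-phenyl thionocarbonate of F8 | O=C1C=C(CC(OC(=S)Oc2ccccc2)[C@H](C)[C@@H](O[Si](C)(C)C(C)(C)C)C(C)=C)OC1(C)C
F10 | step 15 | (5aR,6S,7S,9aS)-2,2,5a,7-tetramethyl-6-(prop-2-yn-1-yl)decahydro-1-benzoxepin-6-ol | C[C@H]1CC[C@@H]2OC(C)(C)CCC[C@@]2(C)[C@]1(O)CC#C
F11 | step 35 | (5aR,6S,7S,9aS)-6-(3-iodopropyl)-2,2,5a,7-tetramethyldecahydro-1-benzoxepin-6-ol | C[C@H]1CC[C@@H]2OC(C)(C)CCC[C@@]2(C)[C@]1(O)CCCI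
F12 | step 35 | triphenylphosphonium iodide from F11 | C[C@H]1CC[C@@H]2OC(C)(C)CCC[C@@]2(C)[C@]1(O)CCC[P+](c1ccccc1)(c1ccccc1)c1ccccc1.[I-]
A1 | alternative 1 | 6-(methoxymethoxy)-5-(arylmethyl)-4,4-dimethylcyclohex-2-en-1-one (C6 unassigned) | O=C1C=CC(C)(C)[C@H](Cc2cc(O[Si](C(C)C)(C(C)C)C(C)C)ccc2OCc2ccccc2)C1OCOC
A2 | alternative 1 | bridgehead-alkoxy bicyclo[2.2.2]octanone ester | COC(=O)[C@H]1C[C@@]2(OCOC)C(=O)C[C@@H]1C(C)(C)[C@@H]2Cc1cc(O[Si](C(C)C)(C(C)C)C(C)C)ccc1OCc1ccccc1
A3 | alternative 2 | ethyl 6,7:10,11-diepoxy-7,11-dimethyl-3-oxododecanoate | CCOC(=O)CC(=O)CC[C@@H]1O[C@@]1(C)CC[C@@H]1OC1(C)C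
A4 | alternative 2 | trans-fused hydroxy-oxepane ring A β-keto ester | O=C1CC[C@@H]2OC(C)(C)[C@@H](O)CC[C@@]2(C)[C@@H]1C(=O)OCC
A5 | alternative 3 | trans-decalone with ketone next to the ring-fusion methine | C1CC[C@@H]2C(=O)CCC[C@@]2(C)[C@@H]1O[Si](C)(C)C(C)(C)C
A6 | alternative 3 | trans-fused seven-membered lactone on ring A | C1CC[C@@H]2OC(=O)CCC[C@@]2(C)[C@@H]1O[Si](C)(C)C(C)(C)C
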